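## Retrosynthetic overview

- The methyl ester comes from methanolysis of an N-acyl thiazolidinethione; the C2–C3 bond comes from anti addition of a chiral titanium propionate enolate to a cyclic peroxycarbenium ion (from a 3-methoxy-1,2-dioxane).
- The 1,2-dioxane is the only ring made; it is closed at O–C3 by acid transacetalisation of a tertiary hydroperoxide onto a masked aldehyde.
- The C6–OO bond comes from cobalt-catalysed Markovnikov hydroperoxysilylation of a trisubstituted alkene.
- The key C5–C6 bond joins the methyl ketone carbon of 4-oxo-dihydro-β-ionone to a β-formylethyl (homoenolate, d3) phosphorus ylide.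
- The ring ketone comes from allylic oxidation of commercial dihydro-β-ionone; the cyclohexene ring is bought.

Assumption: the quinine-derived cyclocondensation catalyst named in the fallback to step 5 is taken to deliver the (3R,4S)-lactone; if it delivers the antipode, its quinidine-derived pseudo-enantiomer is used.

## Route

Step 1
Reactants: 1 dihydro-β-ionone [4-(2,6,6-trimethylcyclohex-1-en-1-yl)butan-2-one]
Product: 2 4-(2,6,6-trimethyl-3-oxocyclohex-1-en-1-yl)butan-2-one
Conditions: CrO3, 3,5-dimethylpyrazole, CH2Cl2, −20 °C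
Reagents that add atoms: chromium trioxide, O=[Cr](=O)=O
Why: Allylic oxidation with the CrO3–3,5-dimethylpyrazole complex should convert the ring CH2 next to the tetrasubstituted alkene into the enone, because the side-chain allylic CH2 is more hindered (it sits on the alkene carbon that bears the gem-dimethyl carbon) and the vinylic methyl is primary, while the saturated methyl ketone is untouched; no stereocentre is formed.

Step 2
Reactants: 2 4-(2,6,6-trimethyl-3-oxocyclohex-1-en-1-yl)butan-2-one; 3 [2-(1,3-dioxolan-2-yl)ethyl]triphenylphosphonium bromide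
Product: 5 3-[5-(1,3-dioxolan-2-yl)-3-methylpent-3-en-1-yl]-2,4,4-trimethylcyclohex-2-en-1-one (E/Z mixture), via phosphorus ylide 4 (not isolated)
Conditions: 3, KN(SiMe3)2, THF, 0 °C; then 2, −78 °C to rt
Reagents that add atoms: none
Why: Wittig olefination with a β-formylethyl ylide, a homoenolate (d3) equivalent whose nucleophilic carbon is the normally electrophilic β-carbon of a masked propanal, joins C-5 to the electrophilic ketone carbon C-6; the unconjugated methyl ketone should react faster than the conjugated, α-substituted ring ketone, and the E/Z ratio is irrelevant because both isomers give the same C-6 radical in step 3.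

Step 3
Reactants: 5 3-[5-(1,3-dioxolan-2-yl)-3-methylpent-3-en-1-yl]-2,4,4-trimethylcyclohex-2-en-1-one
Product: 6 3-{5-(1,3-dioxolan-2-yl)-3-methyl-3-[(triethylsilyl)peroxy]pentyl}-2,4,4-trimethylcyclohex-2-en-1-one (racemic at the peroxide carbon)
Conditions: Co(acac)2 (10 mol %), O2 (1 atm), Et3SiH, ClCH2CH2Cl, rt
Reagents that add atoms: dioxygen, O=O; triethylsilane, CC[SiH](CC)CC
Why: Mukaiyama–Isayama hydroperoxysilylation: hydrogen-atom transfer from a cobalt hydride to C-5 of the electron-rich trisubstituted alkene gives the tertiary C-6 radical, which captures O2 and is silylated (the tetrasubstituted enone alkene and the acetal are inert), so the C-6 peroxide forms with Markovnikov regiochemistry but with no facial control, as a 1:1 pair of enantiomers.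

Step 4
Reactants: 6 3-{5-(1,3-dioxolan-2-yl)-3-methyl-3-[(triethylsilyl)peroxy]pentyl}-2,4,4-trimethylcyclohex-2-en-1-one
Product: 8 3-[2-(6-methoxy-3-methyl-1,2-dioxan-3-yl)ethyl]-2,4,4-trimethylcyclohex-2-en-1-one (racemic; anomer mixture), via hydroperoxide 7 (not isolated)
Conditions: TsOH·H2O (10 mol %), MeOH, 0 °C to rt
Reagents that add atoms: methanol, CO
Why: Acid-catalysed desilylation and transacetalisation: the freed tertiary hydroperoxide adds 6-exo to the oxocarbenium ion generated from the dioxolane and methanol caps the peroxyacetal, so the 1,2-dioxane ring closes under thermodynamic control; the acetal carbon is a labile centre that is erased in step 5.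

Step 5
Reactants: 8 3-[2-(6-methoxy-3-methyl-1,2-dioxan-3-yl)ethyl]-2,4,4-trimethylcyclohex-2-en-1-one; 9 (S)-4-isopropyl-3-propanoyl-1,3-thiazolidine-2-thione
Product: 12 (4S)-4-isopropyl-3-[(2R)-2-{(3R,6R)-6-methyl-6-[2-(2,6,6-trimethyl-3-oxocyclohex-1-en-1-yl)ethyl]-1,2-dioxan-3-yl}propanoyl]-1,3-thiazolidine-2-thione, via titanium enolate 10 (not isolated), via peroxycarbenium ion 11 (not isolated)
Conditions: 9, TiCl4, iPr2NEt, CH2Cl2, −78 °C; then 8, SnCl4, −78 to −40 °C; chromatographic separation of the C-6 epimers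
Reagents that add atoms: none
Why: Proposed new method: SnCl4 ionises the methoxy peroxyacetal to the cyclic peroxycarbenium ion 11, which is attacked in an open Mukaiyama-aldol-type transition state by the chelated Z chlorotitanium enolate 10 on the face opposite its isopropyl group (sets 2R) with the C-3 hydrogen in the most hindered position (anti topicity, sets 3R); the closest known reactions are Lewis-acid additions of silyl ketene acetals to 3-alkoxy-1,2-dioxanes and anti-selective additions of this titanium enolate to acetals, and because C-6 is not induced the 6R adduct must be separated from the 6S epimer that forms in equal amount.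

Step 6
Reactants: 12 (4S)-4-isopropyl-3-[(2R)-2-{(3R,6R)-6-methyl-6-[2-(2,6,6-trimethyl-3-oxocyclohex-1-en-1-yl)ethyl]-1,2-dioxan-3-yl}propanoyl]-1,3-thiazolidine-2-thione
Product: 13 diacarperoxide A [methyl (2R)-2-{(3R,6R)-6-methyl-6-[2-(2,6,6-trimethyl-3-oxocyclohex-1-en-1-yl)ethyl]-1,2-dioxan-3-yl}propanoate]
Conditions: MeOH, imidazole, CH2Cl2, rt
Reagents that add atoms: methanol, CO
Why: Imidazole-catalysed methanolysis (nucleophilic acyl substitution) of the activated N-acyl thiazolidinethione gives the methyl ester under near-neutral conditions, which should neither epimerise C-2 nor open the β-peroxy ester by retro-oxa-Michael reaction, and the auxiliary is recovered.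

Origin of the stereocentres: C-2 and C-3 are set in step 5 by the auxiliary. C-6 is created without induction in step 3 and is obtained pure in step 5 only by separating the two diastereomeric adducts, so half of the material is lost there.

## Compound list

1 | dihydro-β-ionone, 4-(2,6,6-trimethylcyclohex-1-en-1-yl)butan-2-one | CC(=O)CCC1=C(C)CCCC1(C)C | starting material
2 | 4-(2,6,6-trimethyl-3-oxocyclohex-1-en-1-yl)butan-2-one | CC(=O)CCC1=C(C)C(=O)CCC1(C)C | intermediate
3 | [2-(1,3-dioxolan-2-yl)ethyl]triphenylphosphonium bromide | [Br-].C1COC(CC[P+](c2ccccc2)(c2ccccc2)c2ccccc2)O1 | starting material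
4 | [2-(1,3-dioxolan-2-yl)ethylidene]triphenylphosphorane (ylide) | C1COC(CC=P(c2ccccc2)(c2ccccc2)c2ccccc2)O1 | intermediate
5 | 3-[5-(1,3-dioxolan-2-yl)-3-methylpent-3-en-1-yl]-2,4,4-trimethylcyclohex-2-en-1-one (E/Z mixture) | CC(CCC1=C(C)C(=O)CCC1(C)C)=CCC1OCCO1 | intermediate
6 | 3-{5-(1,3-dioxolan-2-yl)-3-methyl-3-[(triethylsilyl)peroxy]pentyl}-2,4,4-trimethylcyclohex-2-en-1-one (racemic) | CC(CCC1=C(C)C(=O)CCC1(C)C)(CCC1OCCO1)OO[Si](CC)(CC)CC | intermediate
7 | 3-[5-(1,3-dioxolan-2-yl)-3-hydroperoxy-3-methylpentyl]-2,4,4-trimethylcyclohex-2-en-1-one (racemic) | CC(CCC1=C(C)C(=O)CCC1(C)C)(CCC1OCCO1)OO | intermediate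
8 | 3-[2-(6-methoxy-3-methyl-1,2-dioxan-3-yl)ethyl]-2,4,4-trimethylcyclohex-2-en-1-one (racemic, anomer mixture) | COC1CCC(C)(CCC2=C(C)C(=O)CCC2(C)C)OO1 | intermediate
9 | (S)-4-isopropyl-3-propanoyl-1,3-thiazolidine-2-thione | CCC(=O)N1[C@@H](C(C)C)CSC1=S | starting material
10 | trichlorotitanium (Z)-enolate of 9 | C/C=C(\O[Ti](Cl)(Cl)Cl)N1[C@@H](C(C)C)CSC1=S | intermediate
11 | cyclic peroxycarbenium ion, 6-methyl-6-[2-(2,6,6-trimethyl-3-oxocyclohex-1-en-1-yl)ethyl]-5,6-dihydro-4H-1,2-dioxin-2-ium (racemic) | CC1(CCC2=C(C)C(=O)CCC2(C)C)CCC=[O+]O1 | intermediate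
12 | (4S)-4-isopropyl-3-[(2R)-2-{(3R,6R)-6-methyl-6-[2-(2,6,6-trimethyl-3-oxocyclohex-1-en-1-yl)ethyl]-1,2-dioxan-3-yl}propanoyl]-1,3-thiazolidine-2-thione | CC(C)[C@H]1CSC(=S)N1C(=O)[C@H](C)[C@H]1CC[C@@](C)(CCC2=C(C)C(=O)CCC2(C)C)OO1 | intermediate
13 | diacarperoxide A, methyl (2R)-2-{(3R,6R)-6-methyl-6-[2-(2,6,6-trimethyl-3-oxocyclohex-1-en-1-yl)ethyl]-1,2-dioxan-3-yl}propanoate | COC(=O)[C@H](C)[C@H]1CC[C@@](C)(CCC2=C(C)C(=O)CCC2(C)C)OO1 | target

## Step count and risks

Total step count: 6. Longest linear sequence: 6 steps (1 to 13).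

**Step 5** is the most likely to fail. A chiral titanium enolate has not been added to a peroxycarbenium ion before; the Lewis acids may fragment the peroxyacetal, and the C-6 epimers must be separable. The fallback sets out from 5 and comes back at 13; it fixes C-2 and C-3 differently but still gives both C-6 epimers.
- The dioxolane of 5 is hydrolysed (pyridinium tosylate, wet acetone) to 4-methyl-6-(2,6,6-trimethyl-3-oxocyclohex-1-en-1-yl)hex-3-enal F1.
- Catalytic asymmetric acyl halide–aldehyde cyclocondensation (propanoyl chloride, iPr2NEt, LiClO4, O-trimethylsilylquinine, −78 °C) gives the cis-lactone (3R,4S)-3-methyl-4-[3-methyl-5-(2,6,6-trimethyl-3-oxocyclohex-1-en-1-yl)pent-2-en-1-yl]oxetan-2-one F2.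
- Co(acac)2/O2/Et3SiH peroxidation of the alkene gives (3R,4S)-3-methyl-4-{3-methyl-3-[(triethylsilyl)peroxy]-5-(2,6,6-trimethyl-3-oxocyclohex-1-en-1-yl)pentyl}oxetan-2-one F3.
- Bu4NF and then Cs2CO3 in DMF free the peroxide anion, which opens the lactone at its O-bearing carbon by intramolecular SN2 with inversion. This gives the caesium salt of (2R)-2-{(3R,6R)-6-methyl-6-[2-(2,6,6-trimethyl-3-oxocyclohex-1-en-1-yl)ethyl]-1,2-dioxan-3-yl}propanoic acid F4 together with its C-6 epimer.
- MeI in the same flask and chromatography give 13.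

**Step 2** is the second risk. The basic ylide may deprotonate the enone or the methyl ketone, or attack the ring ketone. The fallback sets out from 1 and comes back at 8; it moves the olefination to a stage where no second ketone exists and installs the ring ketone late.
- Ylide 4 and 1 give 2-[3-methyl-5-(2,6,6-trimethylcyclohex-1-en-1-yl)pent-2-en-1-yl]-1,3-dioxolane F5.
- Co(acac)2/O2/Et3SiH reacts at the trisubstituted alkene in preference to the tetrasubstituted ring alkene and gives 2-{3-methyl-3-[(triethylsilyl)peroxy]-5-(2,6,6-trimethylcyclohex-1-en-1-yl)pentyl}-1,3-dioxolane F6.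
- TsOH in MeOH passes through the free hydroperoxide 2-[3-hydroperoxy-3-methyl-5-(2,6,6-trimethylcyclohex-1-en-1-yl)pentyl]-1,3-dioxolane F7 to 3-methoxy-6-methyl-6-[2-(2,6,6-trimethylcyclohex-1-en-1-yl)ethyl]-1,2-dioxane F8.
- Allylic oxidation of F8 with CrO3/3,5-dimethylpyrazole gives 8.

**Step 4** is the third risk. Acid may cleave the tertiary hydroperoxide (Hock-type) or leave an open-chain methyl acetal instead of the ring. The fallback sets out from 6 and comes back at 12; it replaces the equilibrium in methanol by hydrolytic unmasking and irreversible acylation.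
- Bu4NF/AcOH desilylates 6 to 7.
- Oxalic acid in wet THF hydrolyses the dioxolane, and the hydroperoxy aldehyde closes to 3-[2-(6-hydroxy-3-methyl-1,2-dioxan-3-yl)ethyl]-2,4,4-trimethylcyclohex-2-en-1-one F9.
- Ac2O/pyridine gives 6-methyl-6-[2-(2,6,6-trimethyl-3-oxocyclohex-1-en-1-yl)ethyl]-1,2-dioxan-3-yl acetate F10.
- Under the conditions of step 5, F10 ionises to 11 and is trapped by 10 to give 12.

## Further compounds

F1 | step 5 | 4-methyl-6-(2,6,6-trimethyl-3-oxocyclohex-1-en-1-yl)hex-3-enal (E/Z mixture) | CC(CCC1=C(C)C(=O)CCC1(C)C)=CCC=O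
F2 | step 5 | (3R,4S)-3-methyl-4-[3-methyl-5-(2,6,6-trimethyl-3-oxocyclohex-1-en-1-yl)pent-2-en-1-yl]oxetan-2-one | C[C@@H]1[C@H](CC=C(C)CCC2=C(C)C(=O)CCC2(C)C)OC1=O
F3 | step 5 | (3R,4S)-3-methyl-4-{3-methyl-3-[(triethylsilyl)peroxy]-5-(2,6,6-trimethyl-3-oxocyclohex-1-en-1-yl)pentyl}oxetan-2-one (both epimers at the peroxide carbon) | C[C@@H]1[C@H](CCC(C)(CCC2=C(C)C(=O)CCC2(C)C)OO[Si](CC)(CC)CC)OC1=O
F4 | step 5 | (2R)-2-{(3R,6R)-6-methyl-6-[2-(2,6,6-trimethyl-3-oxocyclohex-1-en-1-yl)ethyl]-1,2-dioxan-3-yl}propanoic acid | OC(=O)[C@H](C)[C@H]1CC[C@@](C)(CCC2=C(C)C(=O)CCC2(C)C)OO1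
F5 | step 2 | 2-[3-methyl-5-(2,6,6-trimethylcyclohex-1-en-1-yl)pent-2-en-1-yl]-1,3-dioxolane (E/Z mixture) | CC(CCC1=C(C)CCCC1(C)C)=CCC1OCCO1
F6 | step 2 | 2-{3-methyl-3-[(triethylsilyl)peroxy]-5-(2,6,6-trimethylcyclohex-1-en-1-yl)pentyl}-1,3-dioxolane (racemic) | CC(CCC1=C(C)CCCC1(C)C)(CCC1OCCO1)OO[Si](CC)(CC)CC
F7 | step 2 | 2-[3-hydroperoxy-3-methyl-5-(2,6,6-trimethylcyclohex-1-en-1-yl)pentyl]-1,3-dioxolane (racemic) | CC(CCC1=C(C)CCCC1(C)C)(CCC1OCCO1)OO
F8 | step 2 | 3-methoxy-6-methyl-6-[2-(2,6,6-trimethylcyclohex-1-en-1-yl)ethyl]-1,2-dioxane (racemic, anomer mixture) | COC1CCC(C)(CCC2=C(C)CCCC2(C)C)OO1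
F9 | step 4 | 3-[2-(6-hydroxy-3-methyl-1,2-dioxan-3-yl)ethyl]-2,4,4-trimethylcyclohex-2-en-1-one (racemic, anomer mixture) | OC1CCC(C)(CCC2=C(C)C(=O)CCC2(C)C)OO1
F10 | step 4 | 6-methyl-6-[2-(2,6,6-trimethyl-3-oxocyclohex-1-en-1-yl)ethyl]-1,2-dioxan-3-yl acetate (racemic, anomer mixture) | CC(=O)OC1CCC(C)(CCC2=C(C)C(=O)CCC2(C)C)OO1
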